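The runs were computed with made-up constants, noise included.

What is left in a flask says more when I count it as a pool: starting material plus target, the part of the charge I can actually read.

- alpha: starting material 1 M; run made earlier
- flask: starting material 2.0 M; time 4.0 min

alpha run (percent of the starting material charged)

| time / s | starting material / % | target / % |
|---|---|---|
| 10.0 | 78.1 | 12.6 |
| 15.0 | 69.8 | 16.9 |
| 20.0 | 63.0 | 18.5 |
| 30.0 | 50.0 | 21.9 |
| 40.0 | 42.4 | 22.0 |
| 50.0 | 35.1 | 21.0 |

(scatter of a reading: 0.5 percentage points)

- the numbers in the tables scatter with a standard deviation of 0.5 percentage points
- the reaction counts as stopped when no species that holds the starting material changes by six tenths of a point or more over the second half of the time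

- which holds at 4.0 min: what has brought the reaction to rest, or that it has not come to rest (forward and back rates have come level / it is still moving / all of the starting material has reacted)
- conversion of starting material at 4.0 min
- amount of target at 4.0 min, in percent of the starting material charged
- amount of over-reaction product at 4.0 min, in percent of the starting material charged

In the alpha run the pool stands at 56.1 % of the charge at 50.0 s, and the rest is the gap in the mass balance. Dividing target by the pool gives a share that does not depend on how far the pool has shrunk, but the share itself still moves with time. Target's share of the pool, 0.374 at that reading, is up from 0.139 at the first.

I assume that doubling the charge leaves these fractions unchanged, which one run cannot test. From above, target is first capped by its highest reading, 22.0 %. For a tighter figure I pass from a bound to an estimate: the pool leaks at 0.694 min⁻¹ on average, and if it went on so it would hold 0.0624 at 4.0 min, which I take as the top of my bracket for target. From below, I take the faster late leak, 0.744 min⁻¹, and freeze the rising share, which gives 0.0199. Over-reaction product was never read, so I can place it only somewhere within the gap.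

The forecast reads it is still moving, with 98 % converted, 1.5 % target and 96.5 % over-reaction product, on the ground that “doubling concentration changes nothing”, and its target lies below my bracket.

The flask gives it is still moving, with 96.0 % converted, 3.16 % target and 37.6 % over-reaction product. The gap in this flask also holds isomer of the product B, 31.0 %, and isomer of the product A, 22.2 %.

    target → over-reaction product (k = 0.0154 s⁻¹)
    target ⇌ isomer of the product B (K = 12.0, k = 0.0155 s⁻¹)
    starting material ⇌ third isomer (K = 2.30, k = 3.94 × 10⁻⁴ s⁻¹)
    starting material ⇌ target (K = 1.88, k = 0.0185 s⁻¹)
    starting material ⇌ isomer of the product A (K = 2.79, k = 0.00644 s⁻¹)

Target's share of the pool here is 0.440. The same flask read at 10 min has a share of 0.477.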